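**Retrosynthetic overview**
1. Target ⇐ tertiary alcohol (C–OH → C–Br, anti to Cl) ⇐ trans-α-chloro ketone (+ CH3) ⇐ 4-(oxan-2-yl)cyclohexanone: Br, CH3 and Cl of the carbocycle all descend from one ketone at C4′.
2. Enabling feature: the cyclohexane bears carbon substituents only at C1′ (the CH on oxane C2) and at the para carbon C4′. Without the halogens the arms C2′–C3′ and C6′–C5′ are identical CH2CH2 units, so the ring is closed last from a penta-1,4-dien-3-yl group on oxane C2 plus one carbon of CO ([5+1] cyclic hydroboration–carbonylation).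
3. C1′ becomes a stereocentre only after ring closure, by reagent-controlled desymmetrisation of the ketone, which also decides which α-carbon takes Cl.
4. Oxane ring (formed first): 6-endo bromoetherification of a tertiary alcohol onto a prenyl alkene; its C2/C3 pair comes from chelation-controlled pentadienylation of an (S)-α-hydroxy methyl ketone made from methyl (S)-glycidate.
5. Order of ring formation: oxane ring, then cyclohexane ring.

Key step: step 8

Assumption: the (S,S)-lithium amide of step 9 is taken to select the α-methylene that leads to the (1R)-enol ether, by analogy with simple 4-substituted cyclohexanones; if the sense is opposite, the antipodal amine is used in the same way.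

**Step 1**
Reactants: 1 methyl (2S)-oxirane-2-carboxylate; 2 (2-methylprop-1-en-1-yl)magnesium bromide
Product: 3 methyl (2S)-2-hydroxy-5-methylhex-4-enoate
Conditions: CuI (10 mol %), THF, −40 to −20 °C; aq NH4Cl
Reagents that add atoms: none
Why: Copper-catalysed Grignard opening of the terminal epoxide (SN2 at the CH2 carbon) should be faster than attack on the ester, and the stereocentre of 1 is carried unchanged into 3.

**Step 2**
Reactants: 3 methyl (2S)-2-hydroxy-5-methylhex-4-enoate
Product: 4 (2S)-2-hydroxy-N-methoxy-N,5-dimethylhex-4-enamide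
Conditions: MeNH(OMe)·HCl, i-PrMgCl, THF, −20 to 0 °C
Reagents that add atoms: N,O-dimethylhydroxylamine hydrochloride, CNOC.Cl
Why: Aminolysis of the ester by the magnesium amide of N,O-dimethylhydroxylamine (Weinreb amide formation) tolerates the free hydroxyl as its alkoxide and touches no stereocentre.

**Step 3**
Reactants: 4 (2S)-2-hydroxy-N-methoxy-N,5-dimethylhex-4-enamide
Product: 5 (3S)-3-hydroxy-6-methylhept-5-en-2-one
Conditions: MeMgBr (2.5 equiv), THF, −78 to 0 °C; aq NH4Cl
Reagents that add atoms: methylmagnesium bromide, C[Mg]Br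
Why: Weinreb ketone synthesis: the chelated tetrahedral intermediate should stop at the ketone, the first equivalent of Grignard reagent only deprotonating the hydroxyl.

**Step 4**
Reactants: 6 penta-1,4-dien-3-ol
Product: 7 (3E)-5-bromopenta-1,3-diene
Conditions: 48 % aq HBr, 0 °C; used crude
Reagents that add atoms: hydrogen bromide, Br
Why: Acid-promoted allylic substitution with transposition (SN1/SN2′) of the bis-allylic alcohol should give the conjugated primary bromide.

**Step 5**
Reactants: 5 (3S)-3-hydroxy-6-methylhept-5-en-2-one; 7 (3E)-5-bromopenta-1,3-diene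
Product: 8 (4S,5S)-3-ethenyl-4,8-dimethylnona-1,7-diene-4,5-diol
Conditions: In powder, THF/H2O (1:1), rt
Reagents that add atoms: none
Why: Barbier-type indium-mediated pentadienylation should react at the central (γ) carbon of the pentadienyl unit through a six-membered transition state to give the bis-vinyl group, while indium bound to the free α-hydroxyl and the carbonyl oxygen (Cram chelate) directs attack to the face away from the CH2CH=CMe2 chain and so sets C4 as S.

**Step 6**
Reactants: 8 (4S,5S)-3-ethenyl-4,8-dimethylnona-1,7-diene-4,5-diol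
Product: 9 (4S,5S)-5-{[tert-butyl(dimethyl)silyl]oxy}-3-ethenyl-4,8-dimethylnona-1,7-dien-4-ol
Conditions: TBSOTf, 2,6-lutidine, CH2Cl2, −78 °C
Reagents that add atoms: tert-butyldimethylsilyl trifluoromethanesulfonate, CC(C)(C)[Si](C)(C)OS(=O)(=O)C(F)(F)F
Why: Silylation should take the less hindered secondary hydroxyl, which keeps it from competing as a nucleophile in step 7 and leaves the tertiary hydroxyl free.

**Step 7**
Reactants: 9 (4S,5S)-5-{[tert-butyl(dimethyl)silyl]oxy}-3-ethenyl-4,8-dimethylnona-1,7-dien-4-ol
Product: 10 tert-butyl{[(2S,3S,5S)-5-bromo-2,6,6-trimethyl-2-(penta-1,4-dien-3-yl)oxan-3-yl]oxy}dimethylsilane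
Conditions: 2,4,4,6-tetrabromocyclohexa-2,5-dienone (TBCO), MeNO2, 0 °C
Reagents that add atoms: 2,4,4,6-tetrabromocyclohexa-2,5-dienone, O=C1C(Br)=CC(Br)(Br)C=C1Br
Why: Bromoetherification (6-endo, Markovnikov) of the most electron-rich alkene: the tertiary hydroxyl opens the bromonium ion at the dimethyl-substituted carbon anti to bromine through a chair in which Br and the branched pentadienyl group are equatorial and the silyloxy group, flanked by the quaternary carbon, is axial, which should set C5 as S.

**Step 8**
Reactants: 10 tert-butyl{[(2S,3S,5S)-5-bromo-2,6,6-trimethyl-2-(penta-1,4-dien-3-yl)oxan-3-yl]oxy}dimethylsilane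
Product: 12 4-[(2S,3S,5S)-5-bromo-3-{[tert-butyl(dimethyl)silyl]oxy}-2,6,6-trimethyloxan-2-yl]cyclohexan-1-one, via B-thexylborinane 11 (not isolated)
Conditions: ThxBH2 (from BH3·THF and 2,3-dimethylbut-2-ene), THF, 0 °C to rt, high dilution; CO (70 atm), H2O, 50 °C; NaOAc, 30 % H2O2, 40 °C
Reagents that add atoms: carbon monoxide, [C-]#[O+]
Why: Thexylborane should add its two B–H bonds anti-Markovnikov to the two vinyl groups of 10, the second addition intramolecular, so that boron bridges the two terminal carbons in the six-membered borinane 11; CO then binds to boron, the two ring B–CH2 groups migrate in turn from boron to the carbonyl carbon (water stops the sequence before the poorly migrating thexyl group moves), and oxidation of the remaining C–B bond releases the ketone. The closest known reaction type is the cyclic hydroboration–carbonylation of 1,4- and 1,5-dienes with thexylborane, which gives cyclohexanones and cycloheptanones. The cyclohexane ring is closed in a [5+1] mode: five carbons from the penta-1,4-dien-3-yl unit and one from CO, the six-membered boracycle being converted into the six-membered carbocycle by two successive 1,2-shifts that replace boron by carbon. No stereocentre is created: the ring CH lies on the local mirror plane of the 4-substituted cyclohexanone, and the three oxane stereocentres are not touched by neutral borane, CO and buffered peroxide. The step needs terminal regioselectivity in both hydroborations and cyclisation in place of oligomerisation; the bulk of the thexyl group and of the neighbouring quaternary oxane carbon should direct boron to the CH2 termini, and high dilution with the fixed 1,4-diene spacing should favour the borinane. The equatorial secondary bromide, the silyl ether and the di-tertiary ether are inert under these conditions.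

**Step 9**
Reactants: 12 4-[(2S,3S,5S)-5-bromo-3-{[tert-butyl(dimethyl)silyl]oxy}-2,6,6-trimethyloxan-2-yl]cyclohexan-1-one
Product: 14 (2S,4R)-4-[(2S,3S,5S)-5-bromo-3-{[tert-butyl(dimethyl)silyl]oxy}-2,6,6-trimethyloxan-2-yl]-2-chlorocyclohexan-1-one, via trimethylsilyl enol ether 13 (not isolated)
Conditions: LiN[(S)-CH(CH3)Ph]2·LiCl (from the (S,S)-amine hydrochloride and n-BuLi, 2 equiv), THF, −78 °C, then TMSCl; crude 13, NCS, THF, −78 to 0 °C
Reagents that add atoms: N-chlorosuccinimide, O=C1CCC(=O)N1Cl
Why: Group-selective deprotonation of the two α-methylenes by the chiral lithium amide (known desymmetrisation of 4-substituted cyclohexanones) should make the ring CH a stereocentre (1R in 13), and chlorination of the enol ether by NCS along the axial direction should place Cl trans to the equatorial oxanyl group (2S).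

**Step 10**
Reactants: 14 (2S,4R)-4-[(2S,3S,5S)-5-bromo-3-{[tert-butyl(dimethyl)silyl]oxy}-2,6,6-trimethyloxan-2-yl]-2-chlorocyclohexan-1-one
Product: 15 (1R,2S,4R)-4-[(2S,3S,5S)-5-bromo-3-{[tert-butyl(dimethyl)silyl]oxy}-2,6,6-trimethyloxan-2-yl]-2-chloro-1-methylcyclohexan-1-ol
Conditions: MeLi, anhydrous CeCl3, THF, −78 °C; AcOH quench at −78 °C
Reagents that add atoms: methyllithium, [Li]C
Why: 1,2-Addition of the weakly basic organocerium reagent avoids enolisation of the α-chloro ketone, and attack anti to the axial C–Cl bond (Cornforth/polar Felkin–Anh model) should give mainly the 1R carbinol, either epimer converging in step 12.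

**Step 11**
Reactants: 15 (1R,2S,4R)-4-[(2S,3S,5S)-5-bromo-3-{[tert-butyl(dimethyl)silyl]oxy}-2,6,6-trimethyloxan-2-yl]-2-chloro-1-methylcyclohexan-1-ol
Product: 16 (2S,3S,5S)-5-bromo-2-[(1R,3S,4R)-3-chloro-4-hydroxy-4-methylcyclohexyl]-2,6,6-trimethyloxan-3-ol
Conditions: HF·pyridine, THF/pyridine, 0 °C to rt
Reagents that add atoms: none
Why: Fluoride cleavage of the silyl ether under weakly acidic conditions should leave the chlorohydrin and both halides untouched.

**Step 12**
Reactants: 16 (2S,3S,5S)-5-bromo-2-[(1R,3S,4R)-3-chloro-4-hydroxy-4-methylcyclohexyl]-2,6,6-trimethyloxan-3-ol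
Product: 17 (2S,3S,5S)-5-bromo-2-[(1R,3S,4S)-4-bromo-3-chloro-4-methylcyclohexyl]-2,6,6-trimethyloxan-3-ol
Conditions: TMSBr, CH2Cl2, −20 to 0 °C; then MeOH, 0 °C
Reagents that add atoms: bromotrimethylsilane, C[Si](C)(C)Br
Why: SN1 substitution of the tertiary alcohol: the β-chloro tertiary cation is bridged by the axial chlorine, so bromide should enter anti to Cl and axially to give the trans-diaxial bromide with equatorial methyl (4S), which is also the more stable epimer under reversible ionisation; the secondary hydroxyl is only silylated transiently and freed by the methanol quench.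

**Compound list**
1 | methyl (2S)-oxirane-2-carboxylate | COC(=O)[C@@H]1CO1 | starting material
2 | (2-methylprop-1-en-1-yl)magnesium bromide | CC(C)=C[Mg]Br | starting material
3 | methyl (2S)-2-hydroxy-5-methylhex-4-enoate | COC(=O)[C@@H](O)CC=C(C)C | intermediate
4 | (2S)-2-hydroxy-N-methoxy-N,5-dimethylhex-4-enamide | CON(C)C(=O)[C@@H](O)CC=C(C)C | intermediate
5 | (3S)-3-hydroxy-6-methylhept-5-en-2-one | CC(=O)[C@@H](O)CC=C(C)C | intermediate
6 | penta-1,4-dien-3-ol | C=CC(O)C=C | starting material
7 | (3E)-5-bromopenta-1,3-diene | BrC/C=C/C=C | intermediate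
8 | (4S,5S)-3-ethenyl-4,8-dimethylnona-1,7-diene-4,5-diol | O[C@@](C)(C(C=C)C=C)[C@@H](O)CC=C(C)C | intermediate
9 | (4S,5S)-5-{[tert-butyl(dimethyl)silyl]oxy}-3-ethenyl-4,8-dimethylnona-1,7-dien-4-ol | O[C@@](C)(C(C=C)C=C)[C@@H](O[Si](C)(C)C(C)(C)C)CC=C(C)C | intermediate
10 | tert-butyl{[(2S,3S,5S)-5-bromo-2,6,6-trimethyl-2-(penta-1,4-dien-3-yl)oxan-3-yl]oxy}dimethylsilane | CC1(C)O[C@@](C)(C(C=C)C=C)[C@@H](O[Si](C)(C)C(C)(C)C)C[C@@H]1Br | intermediate
11 | 4-[(2S,3S,5S)-5-bromo-3-{[tert-butyl(dimethyl)silyl]oxy}-2,6,6-trimethyloxan-2-yl]-1-(2,3-dimethylbutan-2-yl)borinane (B-thexylborinane) | CC1(C)O[C@@](C)(C2CCB(CC2)C(C)(C)C(C)C)[C@@H](O[Si](C)(C)C(C)(C)C)C[C@@H]1Br | intermediate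
12 | 4-[(2S,3S,5S)-5-bromo-3-{[tert-butyl(dimethyl)silyl]oxy}-2,6,6-trimethyloxan-2-yl]cyclohexan-1-one | CC1(C)O[C@@](C)(C2CCC(=O)CC2)[C@@H](O[Si](C)(C)C(C)(C)C)C[C@@H]1Br | intermediate
13 | tert-butyl{[(2S,3S,5S)-5-bromo-2,6,6-trimethyl-2-[(1R)-4-(trimethylsilyloxy)cyclohex-3-en-1-yl]oxan-3-yl]oxy}dimethylsilane | CC1(C)O[C@@](C)([C@@H]2CCC(O[Si](C)(C)C)=CC2)[C@@H](O[Si](C)(C)C(C)(C)C)C[C@@H]1Br | intermediate
14 | (2S,4R)-4-[(2S,3S,5S)-5-bromo-3-{[tert-butyl(dimethyl)silyl]oxy}-2,6,6-trimethyloxan-2-yl]-2-chlorocyclohexan-1-one | CC1(C)O[C@@](C)([C@@H]2CCC(=O)[C@@H](Cl)C2)[C@@H](O[Si](C)(C)C(C)(C)C)C[C@@H]1Br | intermediate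
15 | (1R,2S,4R)-4-[(2S,3S,5S)-5-bromo-3-{[tert-butyl(dimethyl)silyl]oxy}-2,6,6-trimethyloxan-2-yl]-2-chloro-1-methylcyclohexan-1-ol | CC1(C)O[C@@](C)([C@@H]2CC[C@@](C)(O)[C@@H](Cl)C2)[C@@H](O[Si](C)(C)C(C)(C)C)C[C@@H]1Br | intermediate
16 | (2S,3S,5S)-5-bromo-2-[(1R,3S,4R)-3-chloro-4-hydroxy-4-methylcyclohexyl]-2,6,6-trimethyloxan-3-ol | CC1(C)O[C@@](C)([C@@H]2CC[C@@](C)(O)[C@@H](Cl)C2)[C@@H](O)C[C@@H]1Br | intermediate
17 | (2S,3S,5S)-5-bromo-2-[(1R,3S,4S)-4-bromo-3-chloro-4-methylcyclohexyl]-2,6,6-trimethyloxan-3-ol | CC1(C)O[C@@](C)([C@@H]2CC[C@](C)(Br)[C@@H](Cl)C2)[C@@H](O)C[C@@H]1Br | target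

**Step count and risks**
Total step count: 12. Longest linear sequence: 11 steps (steps 1–3 and 5–12, from 1 to 17); step 4 is a one-step side branch.

Steps most likely to fail:

Step 7. The cyclisation may pass through the alternative chair (wrong configuration at C5), or oxygen may attack the secondary alkene carbon to give a five-membered ether. Fallback: the route sets out again from 9 and no longer depends on the chair preference. The cyclisation is run as before and the ether mixture is separated. Everything that is not 10, in particular the C5 epimer tert-butyl{[(2S,3S,5R)-5-bromo-2,6,6-trimethyl-2-(penta-1,4-dien-3-yl)oxan-3-yl]oxy}dimethylsilane F1, is treated with Zn dust and NH4Cl in EtOH at 60 °C. Reductive β-elimination of the β-bromo ether (Boord-type fragmentation) reopens the ring and returns 9, which is cyclised again, and the route is rejoined at 10.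

Step 9. The base may discriminate poorly between the two α-methylene groups, or the axial chloride may epimerise. Fallback: setting out from 12, no asymmetric induction is asked for. LDA and TMSCl in THF at −78 °C give 13 together with its C1 epimer tert-butyl{[(2S,3S,5S)-5-bromo-2,6,6-trimethyl-2-[(1S)-4-(trimethylsilyloxy)cyclohex-3-en-1-yl]oxan-3-yl]oxy}dimethylsilane F2. NCS then converts the pair into 14 and (2R,4S)-4-[(2S,3S,5S)-5-bromo-3-{[tert-butyl(dimethyl)silyl]oxy}-2,6,6-trimethyloxan-2-yl]-2-chlorocyclohexan-1-one F3. Because of the three oxane stereocentres these two are diastereomers and should be separable by chromatography, and the route is rejoined at 14.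

Step 12. Ionisation of the tertiary alcohol may end in elimination, in capture of bromide syn to chlorine, or in acid-induced opening of the di-tertiary ether assisted by the ring bromide. Fallback: setting out from 14, the methyl group is made from a methylene group and the bromide by addition instead of substitution. Wittig methylenation (Ph3P=CH2, THF, −78 to 0 °C) should give tert-butyl{[(2S,3S,5S)-5-bromo-2-[(1R,3S)-3-chloro-4-methylidenecyclohexyl]-2,6,6-trimethyloxan-3-yl]oxy}dimethylsilane F4. HF·pyridine then frees (2S,3S,5S)-5-bromo-2-[(1R,3S)-3-chloro-4-methylidenecyclohexyl]-2,6,6-trimethyloxan-3-ol F5. Markovnikov addition of anhydrous HBr in CH2Cl2 at −78 °C, with bromide entering anti to the axial chlorine, should give 17 directly, so the route is rejoined at 17.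

**Further compounds**
F1 | step 7 | tert-butyl{[(2S,3S,5R)-5-bromo-2,6,6-trimethyl-2-(penta-1,4-dien-3-yl)oxan-3-yl]oxy}dimethylsilane | CC1(C)O[C@@](C)(C(C=C)C=C)[C@@H](O[Si](C)(C)C(C)(C)C)C[C@H]1Br
F2 | step 9 | tert-butyl{[(2S,3S,5S)-5-bromo-2,6,6-trimethyl-2-[(1S)-4-(trimethylsilyloxy)cyclohex-3-en-1-yl]oxan-3-yl]oxy}dimethylsilane | CC1(C)O[C@@](C)([C@H]2CCC(O[Si](C)(C)C)=CC2)[C@@H](O[Si](C)(C)C(C)(C)C)C[C@@H]1Br
F3 | step 9 | (2R,4S)-4-[(2S,3S,5S)-5-bromo-3-{[tert-butyl(dimethyl)silyl]oxy}-2,6,6-trimethyloxan-2-yl]-2-chlorocyclohexan-1-one | CC1(C)O[C@@](C)([C@H]2CCC(=O)[C@H](Cl)C2)[C@@H](O[Si](C)(C)C(C)(C)C)C[C@@H]1Br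
F4 | step 12 | tert-butyl{[(2S,3S,5S)-5-bromo-2-[(1R,3S)-3-chloro-4-methylidenecyclohexyl]-2,6,6-trimethyloxan-3-yl]oxy}dimethylsilane | CC1(C)O[C@@](C)([C@@H]2CCC(=C)[C@@H](Cl)C2)[C@@H](O[Si](C)(C)C(C)(C)C)C[C@@H]1Br
F5 | step 12 | (2S,3S,5S)-5-bromo-2-[(1R,3S)-3-chloro-4-methylidenecyclohexyl]-2,6,6-trimethyloxan-3-ol | CC1(C)O[C@@](C)([C@@H]2CCC(=C)[C@@H](Cl)C2)[C@@H](O)C[C@@H]1Br
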